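The lactone ring of the target, O1–C2(=O)–C3=C4–C5(O-acyl)–C6, has the oxidation pattern of a ring-expanded 2-furyl carbinol: the four furan carbons map onto C2–C5 and the carbinol carbon onto C6. Everything therefore rests on an anodic Achmatowicz ring expansion of (S)-1-(furan-2-yl)prop-2-en-1-ol, which in one operation forms the O1–C2 bond, the six-membered ring, the Z C3=C4 alkene and the C5 carbonyl. The precursor is simply the resolved furfural–vinyl Grignard adduct. C6 then relays its configuration to C5 (lactol oxidation, anti hydride delivery); cross-metathesis extends the vinyl group, and a citronellene-derived dienoic acid is esterified onto O5 before a single acidic deprotection.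

Key step: step 3

Remark: the target is read as (5S,6S)-cis on the ring (numbering O1, C2(=O) to C6) and (2E,4E,6R,11S) in the acyl chain. No structure needed correction: the S carbinol gives 6S because the order O > ring carbon > vinyl holds at every stage. C11 (S) is taken from (S)-propylene oxide and is masked as a triethylsilyl ether that falls together with the tert-butyl ester.
Assumption: the lipase follows its usual preference for secondary carbinols (furyl as large, vinyl as medium group), so the R enantiomer is acetylated and the S alcohol is recovered.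

Step 1
Reactants: 1 furfural; 2 vinylmagnesium bromide
Product: 3 rac-1-(furan-2-yl)prop-2-en-1-ol
Conditions: THF, −78 → 0 °C; sat. aq. NH4Cl
Reagents that add atoms: none
Why: Grignard 1,2-addition of the vinyl nucleophile to the aldehyde gives the secondary carbinol, whose new stereocentre is formed racemic and is resolved in step 2.

Step 2
Reactants: 3 rac-1-(furan-2-yl)prop-2-en-1-ol
Product: 4 (S)-1-(furan-2-yl)prop-2-en-1-ol
Conditions: immobilised Candida antarctica lipase B (Novozym 435), vinyl acetate (3 equiv), MTBE, 30 °C, stopped slightly past half conversion; chromatography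
Reagents that add atoms: none
Why: Lipase-catalysed kinetic resolution by irreversible transesterification should acetylate the R enantiomer (Kazlauskas preference) and leave the S alcohol enantioenriched, so the stereocentre is selected and not created.

Step 3
Reactants: 4 (S)-1-(furan-2-yl)prop-2-en-1-ol
Product: 7 (2S)-6-hydroxy-2-vinyl-2H-pyran-3(6H)-one (anomer mixture), via dimethoxydihydrofuran carbinol 5 (not isolated), via Z-hydroxyoxoenal 6 (not isolated)
Conditions: undivided cell, graphite anode, Ni cathode, NH4Br (0.1 equiv), MeOH, −15 °C, constant current, ca. 2.2 F/mol; then MeOH stripped cold, THF/H2O (4:1), H2SO4 (cat.), 0 °C → rt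
Reagents that add atoms: water, O (methanol, CO, supplies only the two methoxy groups of intermediate 5, which are lost again on hydrolysis)
Why: Bromide is oxidised at the anode to an electrophilic bromine species that attacks the furan, and two methanol molecules trap the resulting oxocarbenium ions, a net two-electron 1,4-dimethoxylation to 5 (hydrogen leaves at the cathode); aqueous acid then hydrolyses both acetal carbons to the Z-4-oxo-enal 6, whose carbinol hydroxyl adds to the aldehyde. The closest known reaction type is the Achmatowicz rearrangement in its Clauson-Kaas anodic methoxylation form, which is established for 2-furyl carbinols. The pyranone ring closes by 6-exo-trig hemiacetalisation that forms the O1–C2 bond (target numbering), and the Z geometry inherited from the furan holds hydroxyl and aldehyde within reach. The only new stereocentre is the hemiacetal carbon, which equilibrates under anomeric control to a mixture and is erased in step 4, while the carbinol centre is never touched and stays S. The step needs chemoselectivity for the furan over the vinyl group, secured by the far higher electron density of the furan toward the mediator, by the low temperature and by limiting the charge, and it needs the allylic carbinol to survive hydrolysis, secured by brief exposure to dilute acid at 0 °C.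

Step 4
Reactants: 7 (2S)-6-hydroxy-2-vinyl-2H-pyran-3(6H)-one
Product: 8 (6S)-6-vinyl-2H-pyran-2,5(6H)-dione
Conditions: CrO3/H2SO4 (Jones reagent), acetone, 0 °C, 15 min; iPrOH quench; cold extractive work-up, crude used at once
Reagents that add atoms: none
Why: Jones oxidation of the hemiacetal C–H gives the lactone carbonyl within minutes in an acidic, base-free medium, which removes the anomeric mixture and leaves C6 as the only stereocentre of a dione that is kept cold and reduced immediately.

Step 5
Reactants: 8 (6S)-6-vinyl-2H-pyran-2,5(6H)-dione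
Product: 9 (5S,6S)-5-hydroxy-6-vinyl-5,6-dihydro-2H-pyran-2-one
Conditions: NaBH4, CeCl3·7H2O, MeOH/CH2Cl2 (1:1), −78 °C; sat. aq. NH4Cl
Reagents that add atoms: none
Why: Luche reduction should deliver hydride 1,2 to the cerium-activated C5 ketone from the face opposite the C6 vinyl group of the nearly flat ring, which sets C5 as S and cis to C6 and should outpace enolisation at −78 °C.

Step 6
Reactants: 9 (5S,6S)-5-hydroxy-6-vinyl-5,6-dihydro-2H-pyran-2-one; 10 tert-butyl acrylate
Product: 11 tert-butyl (2E)-3-[(2S,3S)-3-hydroxy-6-oxo-3,6-dihydro-2H-pyran-2-yl]prop-2-enoate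
Conditions: tert-butyl acrylate (5 equiv), second-generation Hoveyda–Grubbs catalyst RuCl2(H2IMes)(=CH-C6H4-2-OiPr) (5 mol %), CH2Cl2, 40 °C
Reagents that add atoms: none
Why: Olefin cross-metathesis between the terminal vinyl group and excess acrylate should give the E enoate under thermodynamic control, while the conjugated endocyclic alkene of the unstrained lactone is not engaged.

Step 7
Reactants: 12 (R)-3,7-dimethylocta-1,6-diene (citronellene)
Product: 14 (R)-4-methylhex-5-en-1-ol, via (R)-4-methylhex-5-enal 13 (not isolated)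
Conditions: O3 (1.0 equiv, Sudan Red 7B end-point), CH2Cl2/MeOH (4:1), −78 °C; then NaBH4, −78 °C → rt
Reagents that add atoms: ozone, [O-][O+]=O
Why: Chemoselective ozonolysis cleaves the electron-rich trisubstituted alkene faster than the vinyl group, and borohydride reduces the aldehyde in the same flask without touching the remote methyl stereocentre.

Step 8
Reactants: 14 (R)-4-methylhex-5-en-1-ol
Product: 15 (R)-6-bromo-3-methylhex-1-ene
Conditions: CBr4, PPh3, CH2Cl2, 0 °C
Reagents that add atoms: carbon tetrabromide, BrC(Br)(Br)Br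
Why: Appel bromination converts the primary alcohol into the bromide by SN2 displacement of the oxyphosphonium group under neutral conditions.

Step 9
Reactants: 15 (R)-6-bromo-3-methylhex-1-ene; 16 (S)-propylene oxide
Product: 18 (2S,7R)-7-methylnon-8-en-2-ol, via alkylmagnesium bromide 17 (not isolated)
Conditions: Mg, THF, 40 °C; then CuI (10 mol %), (S)-propylene oxide, −30 → 0 °C; sat. aq. NH4Cl
Reagents that add atoms: none
Why: Copper-catalysed opening of the epoxide by the Grignard reagent occurs at the unsubstituted carbon, so the S carbinol centre of the epoxide is not a reacting centre and becomes C11 of the target unchanged.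

Step 10
Reactants: 18 (2S,7R)-7-methylnon-8-en-2-ol
Product: 19 triethyl{[(2S,7R)-7-methylnon-8-en-2-yl]oxy}silane
Conditions: TESCl, imidazole, CH2Cl2, 0 °C → rt
Reagents that add atoms: chlorotriethylsilane, CC[Si](Cl)(CC)CC
Why: Silylation of the secondary alcohol installs an ether that tolerates ozone, ylides and hydroxide but is cleaved under the final acid treatment.

Step 11
Reactants: 19 triethyl{[(2S,7R)-7-methylnon-8-en-2-yl]oxy}silane
Product: 21 (2R,7S)-2-methyl-7-(triethylsilyloxy)octanal, via secondary ozonide 20 (not isolated)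
Conditions: O3, CH2Cl2, −78 °C; then PPh3, −78 °C → rt
Reagents that add atoms: ozone, [O-][O+]=O
Why: Ozonolysis with reductive phosphine work-up cleaves the terminal alkene to the α-methyl aldehyde under neutral conditions that should not epimerise the adjacent stereocentre.

Step 12
Reactants: 21 (2R,7S)-2-methyl-7-(triethylsilyloxy)octanal; 22 2-(triphenylphosphoranylidene)propanal
Product: 23 (2E,4R,9S)-2,4-dimethyl-9-(triethylsilyloxy)dec-2-enal
Conditions: toluene, 90 °C
Reagents that add atoms: none
Why: Wittig olefination with the stabilised formyl ylide is E-selective for the trisubstituted enal, and the weakly basic ylide should leave the α-stereocentre intact while the α-branched product resists a second homologation.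

Step 13
Reactants: 23 (2E,4R,9S)-2,4-dimethyl-9-(triethylsilyloxy)dec-2-enal; 24 methyl (triphenylphosphoranylidene)acetate
Product: 25 methyl (2E,4E,6R,11S)-4,6-dimethyl-11-(triethylsilyloxy)dodeca-2,4-dienoate
Conditions: CH2Cl2, 40 °C
Reagents that add atoms: none
Why: Wittig olefination with the stabilised ester ylide adds the C1–C2 unit and should give the 2E alkene, completing the E,E-dienoate.

Step 14
Reactants: 25 methyl (2E,4E,6R,11S)-4,6-dimethyl-11-(triethylsilyloxy)dodeca-2,4-dienoate
Product: 26 (2E,4E,6R,11S)-4,6-dimethyl-11-(triethylsilyloxy)dodeca-2,4-dienoic acid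
Conditions: LiOH·H2O, THF/MeOH/H2O (3:1:1), 0 °C → rt; then dil. HCl to pH 4, 0 °C
Reagents that add atoms: lithium hydroxide, [Li+].[OH-]
Why: Saponification of the methyl ester by acyl–oxygen cleavage leaves the secondary silyl ether and the diene untouched, and the cold, mildly acidic work-up spares the silyl group.

Step 15
Reactants: 11 tert-butyl (2E)-3-[(2S,3S)-3-hydroxy-6-oxo-3,6-dihydro-2H-pyran-2-yl]prop-2-enoate; 26 (2E,4E,6R,11S)-4,6-dimethyl-11-(triethylsilyloxy)dodeca-2,4-dienoic acid
Product: 27 tert-butyl (2E)-3-[(2S,3S)-3-{[(2E,4E,6R,11S)-4,6-dimethyl-11-(triethylsilyloxy)dodeca-2,4-dienoyl]oxy}-6-oxo-3,6-dihydro-2H-pyran-2-yl]prop-2-enoate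
Conditions: N-(3-dimethylaminopropyl)-N'-ethylcarbodiimide hydrochloride (EDC·HCl), DMAP (0.2 equiv), CH2Cl2, 0 °C
Reagents that add atoms: none
Why: Steglich-type carbodiimide esterification acylates the C5 hydroxyl with retention, and only catalytic DMAP at 0 °C is used so that the base-sensitive C6–H/C5–O array is not driven to elimination.

Step 16
Reactants: 27 tert-butyl (2E)-3-[(2S,3S)-3-{[(2E,4E,6R,11S)-4,6-dimethyl-11-(triethylsilyloxy)dodeca-2,4-dienoyl]oxy}-6-oxo-3,6-dihydro-2H-pyran-2-yl]prop-2-enoate
Product: 28 (2E)-3-[(2S,3S)-3-{[(2E,4E,6R,11S)-11-hydroxy-4,6-dimethyldodeca-2,4-dienoyl]oxy}-6-oxo-3,6-dihydro-2H-pyran-2-yl]prop-2-enoic acid (CNP0107712.2)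
Conditions: TFA/CH2Cl2 (1:4), H2O (5 equiv), 0 °C → rt
Reagents that add atoms: none
Why: Acidolysis removes the tert-butyl ester through the tert-butyl cation (loss of isobutene) and the triethylsilyl ether by protodesilylation in the same medium, to which the lactone, the allylic ester and the dienoate should be stable.

Compound list
1 | furfural | O=Cc1ccco1 | starting material
2 | vinylmagnesium bromide | C=C[Mg]Br | starting material
3 | rac-1-(furan-2-yl)prop-2-en-1-ol | OC(c1ccco1)C=C | intermediate
4 | (S)-1-(furan-2-yl)prop-2-en-1-ol | O[C@H](c1ccco1)C=C | intermediate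
5 | (1S)-1-(2,5-dimethoxy-2,5-dihydrofuran-2-yl)prop-2-en-1-ol (acetal diastereomers, not isolated) | O[C@H](C1(OC)C=CC(OC)O1)C=C | intermediate
6 | (2Z,5S)-5-hydroxy-4-oxohepta-2,6-dienal (not isolated) | O[C@H](C(=O)/C=C\C=O)C=C | intermediate
7 | (2S)-6-hydroxy-2-vinyl-2H-pyran-3(6H)-one (anomer mixture) | O=C1C=CC(O)O[C@H]1C=C | intermediate
8 | (6S)-6-vinyl-2H-pyran-2,5(6H)-dione | O=C1C=CC(=O)O[C@H]1C=C | intermediate
9 | (5S,6S)-5-hydroxy-6-vinyl-5,6-dihydro-2H-pyran-2-one | O[C@H]1C=CC(=O)O[C@H]1C=C | intermediate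
10 | tert-butyl acrylate | C=CC(=O)OC(C)(C)C | starting material
11 | tert-butyl (2E)-3-[(2S,3S)-3-hydroxy-6-oxo-3,6-dihydro-2H-pyran-2-yl]prop-2-enoate | O[C@H]1C=CC(=O)O[C@H]1/C=C/C(=O)OC(C)(C)C | intermediate
12 | (R)-3,7-dimethylocta-1,6-diene (citronellene) | C=C[C@H](C)CCC=C(C)C | starting material
13 | (R)-4-methylhex-5-enal (not isolated) | C=C[C@H](C)CCC=O | intermediate
14 | (R)-4-methylhex-5-en-1-ol | C=C[C@H](C)CCCO | intermediate
15 | (R)-6-bromo-3-methylhex-1-ene | C=C[C@H](C)CCCBr | intermediate
16 | (S)-propylene oxide | C[C@H]1CO1 | starting material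
17 | [(4R)-4-methylhex-5-en-1-yl]magnesium bromide (not isolated) | C=C[C@H](C)CCC[Mg]Br | intermediate
18 | (2S,7R)-7-methylnon-8-en-2-ol | C=C[C@H](C)CCCC[C@H](C)O | intermediate
19 | triethyl{[(2S,7R)-7-methylnon-8-en-2-yl]oxy}silane | C=C[C@H](C)CCCC[C@H](C)O[Si](CC)(CC)CC | intermediate
20 | 3-[(2R,7S)-7-(triethylsilyloxy)octan-2-yl]-1,2,4-trioxolane (secondary ozonide, not isolated) | O1OC(OC1)[C@H](C)CCCC[C@H](C)O[Si](CC)(CC)CC | intermediate
21 | (2R,7S)-2-methyl-7-(triethylsilyloxy)octanal | O=C[C@H](C)CCCC[C@H](C)O[Si](CC)(CC)CC | intermediate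
22 | 2-(triphenylphosphoranylidene)propanal | CC(C=O)=P(c1ccccc1)(c1ccccc1)c1ccccc1 | starting material
23 | (2E,4R,9S)-2,4-dimethyl-9-(triethylsilyloxy)dec-2-enal | O=C/C(C)=C/[C@H](C)CCCC[C@H](C)O[Si](CC)(CC)CC | intermediate
24 | methyl (triphenylphosphoranylidene)acetate | COC(=O)C=P(c1ccccc1)(c1ccccc1)c1ccccc1 | starting material
25 | methyl (2E,4E,6R,11S)-4,6-dimethyl-11-(triethylsilyloxy)dodeca-2,4-dienoate | COC(=O)/C=C/C(C)=C/[C@H](C)CCCC[C@H](C)O[Si](CC)(CC)CC | intermediate
26 | (2E,4E,6R,11S)-4,6-dimethyl-11-(triethylsilyloxy)dodeca-2,4-dienoic acid | OC(=O)/C=C/C(C)=C/[C@H](C)CCCC[C@H](C)O[Si](CC)(CC)CC | intermediate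
27 | tert-butyl (2E)-3-[(2S,3S)-3-{[(2E,4E,6R,11S)-4,6-dimethyl-11-(triethylsilyloxy)dodeca-2,4-dienoyl]oxy}-6-oxo-3,6-dihydro-2H-pyran-2-yl]prop-2-enoate | CC(/C=C/C(=O)O[C@H]1C=CC(=O)O[C@H]1/C=C/C(=O)OC(C)(C)C)=C\[C@H](C)CCCC[C@H](C)O[Si](CC)(CC)CC | intermediate
28 | (2E)-3-[(2S,3S)-3-{[(2E,4E,6R,11S)-11-hydroxy-4,6-dimethyldodeca-2,4-dienoyl]oxy}-6-oxo-3,6-dihydro-2H-pyran-2-yl]prop-2-enoic acid | CC(/C=C/C(=O)O[C@H]1C=CC(=O)O[C@H]1/C=C/C(=O)O)=C\[C@H](C)CCCC[C@H](C)O | target

Total step count: 16. Longest linear sequence: 10 steps (steps 7 to 16, from citronellene); the ring branch runs through steps 1 to 6 and joins at step 15.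

Steps most likely to fail

Step 4. The enedione lactone may enolise toward the achiral, aromatic 5-hydroxy-6-vinyl-2-pyranone during oxidation or work-up, which erodes the C6 configuration and the material balance before hydride can be delivered. The fallback avoids the dione: C5 is reduced at the acetal oxidation level and C2 is oxidised only after C5 carries the acyl chain. It sets out from 7 and comes back at 28.
- Lactol 7 is converted with HC(OMe)3 and BF3·OEt2 into the methyl acetal (2S)-6-methoxy-2-vinyl-2H-pyran-3(6H)-one F1.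
- NaBH4/CeCl3 reduction of F1 should give, in the sense usual for 6-alkoxy-2H-pyran-3(6H)-ones, the 2,3-trans alcohol (2S,3R)-6-methoxy-2-vinyl-3,6-dihydro-2H-pyran-3-ol F2.
- Mitsunobu esterification of F2 with acid 26 (PPh3, DIAD) inverts C3 and gives the cis ester (2S,3S)-6-methoxy-2-vinyl-3,6-dihydro-2H-pyran-3-yl (2E,4E,6R,11S)-4,6-dimethyl-11-(triethylsilyloxy)dodeca-2,4-dienoate F3.
- Aqueous acetic acid in THF hydrolyses the allylic acetal and the silyl ether to the lactol (2S,3S)-6-hydroxy-2-vinyl-3,6-dihydro-2H-pyran-3-yl (2E,4E,6R,11S)-11-hydroxy-4,6-dimethyldodeca-2,4-dienoate F4.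
- MnO2 oxidises the allylic lactol, and not the saturated C11 alcohol, to the lactone (2S,3S)-6-oxo-2-vinyl-3,6-dihydro-2H-pyran-3-yl (2E,4E,6R,11S)-11-hydroxy-4,6-dimethyldodeca-2,4-dienoate F5.
- Cross-metathesis of F5 with 10 gives tert-butyl (2E)-3-[(2S,3S)-3-{[(2E,4E,6R,11S)-11-hydroxy-4,6-dimethyldodeca-2,4-dienoyl]oxy}-6-oxo-3,6-dihydro-2H-pyran-2-yl]prop-2-enoate F6, and TFA in CH2Cl2 releases 28.

Step 5. Hydride may attack syn to the vinyl group to a significant extent, so that the relay from C6 to C5 gives an epimer mixture. The fallback makes the sequence stereoconvergent by setting C5 through SN2 inversion instead of face selection. It sets out from 8 and comes back at 27.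
- The reduction of 8 is run as before and the epimers are separated; the cis alcohol 9 continues unchanged.
- The trans alcohol (5R,6S)-5-hydroxy-6-vinyl-5,6-dihydro-2H-pyran-2-one F7 undergoes the same cross-metathesis with 10 to give tert-butyl (2E)-3-[(2S,3R)-3-hydroxy-6-oxo-3,6-dihydro-2H-pyran-2-yl]prop-2-enoate F8.
- Mitsunobu esterification of F8 with acid 26 (PPh3, DIAD) inverts C5 and gives 27.

Step 15. Under the acylation conditions the new acyloxy group may be lost by E1cB elimination (C6–H is γ to the acrylate ester) to give a 2-pyranone, or acylation of the hindered allylic alcohol may stall. The fallback reverses the order of the two bond formations so that the ester is made while C6 carries only the less acidifying vinyl group. It sets out from 9 and comes back at 27.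
- Alcohol 9 is esterified with acid 26 by the carbodiimide method to give (2S,3S)-6-oxo-2-vinyl-3,6-dihydro-2H-pyran-3-yl (2E,4E,6R,11S)-4,6-dimethyl-11-(triethylsilyloxy)dodeca-2,4-dienoate F9.
- Cross-metathesis of F9 with 10 then takes place at the terminal vinyl group, the trisubstituted and dienoate alkenes of the chain being unreactive, and gives 27.

Further compounds
F1 | step 4 | (2S)-6-methoxy-2-vinyl-2H-pyran-3(6H)-one (anomer mixture) | O=C1C=CC(OC)O[C@H]1C=C
F2 | step 4 | (2S,3R)-6-methoxy-2-vinyl-3,6-dihydro-2H-pyran-3-ol (anomer mixture) | O[C@@H]1C=CC(OC)O[C@H]1C=C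
F3 | step 4 | (2S,3S)-6-methoxy-2-vinyl-3,6-dihydro-2H-pyran-3-yl (2E,4E,6R,11S)-4,6-dimethyl-11-(triethylsilyloxy)dodeca-2,4-dienoate | CC(/C=C/C(=O)O[C@H]1C=CC(OC)O[C@H]1C=C)=C\[C@H](C)CCCC[C@H](C)O[Si](CC)(CC)CC
F4 | step 4 | (2S,3S)-6-hydroxy-2-vinyl-3,6-dihydro-2H-pyran-3-yl (2E,4E,6R,11S)-11-hydroxy-4,6-dimethyldodeca-2,4-dienoate | CC(/C=C/C(=O)O[C@H]1C=CC(O)O[C@H]1C=C)=C\[C@H](C)CCCC[C@H](C)O
F5 | step 4 | (2S,3S)-6-oxo-2-vinyl-3,6-dihydro-2H-pyran-3-yl (2E,4E,6R,11S)-11-hydroxy-4,6-dimethyldodeca-2,4-dienoate | CC(/C=C/C(=O)O[C@H]1C=CC(=O)O[C@H]1C=C)=C\[C@H](C)CCCC[C@H](C)O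
F6 | step 4 | tert-butyl (2E)-3-[(2S,3S)-3-{[(2E,4E,6R,11S)-11-hydroxy-4,6-dimethyldodeca-2,4-dienoyl]oxy}-6-oxo-3,6-dihydro-2H-pyran-2-yl]prop-2-enoate | CC(/C=C/C(=O)O[C@H]1C=CC(=O)O[C@H]1/C=C/C(=O)OC(C)(C)C)=C\[C@H](C)CCCC[C@H](C)O
F7 | step 5 | (5R,6S)-5-hydroxy-6-vinyl-5,6-dihydro-2H-pyran-2-one | O[C@@H]1C=CC(=O)O[C@H]1C=C
F8 | step 5 | tert-butyl (2E)-3-[(2S,3R)-3-hydroxy-6-oxo-3,6-dihydro-2H-pyran-2-yl]prop-2-enoate | O[C@@H]1C=CC(=O)O[C@H]1/C=C/C(=O)OC(C)(C)C
F9 | step 15 | (2S,3S)-6-oxo-2-vinyl-3,6-dihydro-2H-pyran-3-yl (2E,4E,6R,11S)-4,6-dimethyl-11-(triethylsilyloxy)dodeca-2,4-dienoate | CC(/C=C/C(=O)O[C@H]1C=CC(=O)O[C@H]1C=C)=C\[C@H](C)CCCC[C@H](C)O[Si](CC)(CC)CC
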